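**Retrosynthetic overview**

- Feature used (quinone numbering: C1=O, C2–OH, C3–nonadecyl, C4=O, C5–OMe, C6–H): C3 is the central carbon of a cyclic β-dicarbonyl unit (C2–C3–C4), and C4–C5(OMe)=C6–C1=O is a vinylogous ester. The ring is therefore the Dieckmann product of an acyclic 5-oxo ester whose enol ether is the methanol adduct of an ynone.
- Key disconnection: the C3–C4 ring bond (ketone α-carbon onto ester carbonyl) together with the C5–OMe bond (methanol onto a C5≡C6 triple bond), leading back to linear ethyl 4,5-dioxopentacos-2-ynoate. Both bonds form in one flask at the quinone oxidation level, so no redox step follows.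
- The acetylenic diketo ester is cut at both C–C bonds of its 1,2-dione: oxalic bis-Weinreb amide (C1–C2 linchpin) + icosyl Grignard reagent (C3 and the chain) + lithiated triethyl orthopropiolate (C4–C6).
- Ring order: the single carbocycle is closed in the last step.

Key step: step 3

Remark on the chemistry: the target has no stereocentre; the enol ether geometry and the hemiaminal centres of the Weinreb adducts are transient, so nothing stereochemical has to be controlled, and the oxamide and the orthoester alkyne are taken as commercial.

**Step 1**
Reactants: 1 1-bromoicosane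
Product: 2 icosylmagnesium bromide (titrated THF solution, used directly)
Conditions: Mg turnings, I2 (cat.), THF, 50 °C, slow addition of 1
Reagents that add atoms: magnesium, [Mg]
Why: Grignard formation by insertion of magnesium into a primary C–Br bond, where warm THF should keep the long-chain reagent dissolved and slow addition should hold Wurtz coupling down.

**Step 2**
Reactants: 2 icosylmagnesium bromide, 3 N,N'-dimethoxy-N,N'-dimethyloxamide, 4 3,3,3-triethoxyprop-1-yne
Product: 9 ethyl 4,5-dioxopentacos-2-ynoate, via magnesium hemiaminal mono-adduct 5 (not isolated), via lithium acetylide 6 (not isolated), via mixed bis-alkoxide 7 (not isolated), via orthoester ynedione 8 (not isolated)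
Conditions: 3, THF, −78 °C, 2 (1.0 equiv), to 0 °C; then 6 (2 equiv, from 4 and n-BuLi, THF, −78 °C), −78 °C to rt; inverse quench into cold 1 M H2SO4
Reagents that add atoms: water, O
Why: Double Weinreb ketone synthesis on one linchpin, in which each N-methoxy-N-methyl hemiaminal stays a metal chelate until work-up, so the first ketone is never exposed to the acetylide and cannot enolise, and the acid quench should release the 1,2-dione, keep the freed N,O-dimethylhydroxylamine protonated and hydrolyse the orthoester to the ethyl ester.

**Step 3**
Reactants: 9 ethyl 4,5-dioxopentacos-2-ynoate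
Product: 12 irisoquin C (2-hydroxy-5-methoxy-3-nonadecyl-1,4-benzoquinone), via enol ether 10 (not isolated), via sodium quinonolate 11 (not isolated)
Conditions: MeOH/THF, DABCO (10 mol %), 0 °C; then NaOMe (3 equiv), 0 to 40 °C; cold 1 M HCl
Reagents that add atoms: methanol, CO
Why: Proposed new method: DABCO-catalysed conjugate addition of methanol to ynone 9 (chain numbering) should place the methoxy group at C2, the carbon β to the more electron-poor C4 ketone and α to the ester, giving enol ether 10; sodium methoxide then enolises the C5 ketone towards C6, the only enolisable carbon, and the C6 enolate attacks the C1 ester (Dieckmann condensation), which forms the C3–C4 bond of the quinone and expels ethoxide. The closest known reaction types are the amine-catalysed addition of alcohols to ynones, the Dieckmann cyclisation of 5-oxo esters to cyclohexane-1,3-diones and the methoxide-induced rearrangement of enol lactones to cyclic 1,3-diones. The six-membered ring closes in a 6-(enolexo)-exo-trig mode from the (E)-isomer of 10, in which ester and C4 ketone are cis, and the (Z)-isomer is fed in through reversible methoxide addition–elimination at C2. No stereocentre is formed. The step needs C-acylation at C6 to win over O-acylation and over 5-endo attack at C2; both by-paths are reversible in methanolic methoxide, whereas the Claisen product is removed irreversibly as the vinylogous carboxylate 11. The position of the methoxy group next to the new C4 carbonyl is fixed by the conjugate addition before the ring exists, so no later differentiation of the ring oxygens is needed.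

**Compound list**

1 | 1-bromoicosane | CCCCCCCCCCCCCCCCCCCCBr | starting material
2 | icosylmagnesium bromide | CCCCCCCCCCCCCCCCCCCC[Mg]Br | intermediate
3 | N,N'-dimethoxy-N,N'-dimethyloxamide (oxalic acid bis-Weinreb amide) | CON(C)C(=O)C(=O)N(C)OC | starting material
4 | 3,3,3-triethoxyprop-1-yne (triethyl orthopropiolate) | C#CC(OCC)(OCC)OCC | starting material
5 | bromomagnesium alkoxide of 2-hydroxy-N-methoxy-2-[methoxy(methyl)amino]-N-methyldocosanamide (racemic mono-adduct of 2 to 3) | CCCCCCCCCCCCCCCCCCCCC(O[Mg]Br)(N(C)OC)C(=O)N(C)OC | intermediate
6 | (3,3,3-triethoxyprop-1-yn-1-yl)lithium | [Li]C#CC(OCC)(OCC)OCC | intermediate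
7 | mixed bromomagnesium lithium bis-alkoxide of 1,1,1-triethoxy-4,5-bis[methoxy(methyl)amino]pentacos-2-yne-4,5-diol (diastereomer mixture, both collapse to 8) | CCCCCCCCCCCCCCCCCCCCC(O[Mg]Br)(N(C)OC)C(O[Li])(N(C)OC)C#CC(OCC)(OCC)OCC | intermediate
8 | 1,1,1-triethoxypentacos-2-yne-4,5-dione | CCOC(OCC)(OCC)C#CC(=O)C(=O)CCCCCCCCCCCCCCCCCCCC | intermediate
9 | ethyl 4,5-dioxopentacos-2-ynoate | CCOC(=O)C#CC(=O)C(=O)CCCCCCCCCCCCCCCCCCCC | intermediate
10 | ethyl (2E)-2-methoxy-4,5-dioxopentacos-2-enoate (in equilibrium with its 2Z isomer under methoxide) | CCOC(=O)/C(OC)=C\C(=O)C(=O)CCCCCCCCCCCCCCCCCCCC | intermediate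
11 | sodium 4-methoxy-2-nonadecyl-3,6-dioxocyclohexa-1,4-dien-1-olate (sodium salt of 12) | [Na+].[O-]C1=C(CCCCCCCCCCCCCCCCCCC)C(=O)C(OC)=CC1=O | intermediate
12 | irisoquin C, 2-hydroxy-5-methoxy-3-nonadecylcyclohexa-2,5-diene-1,4-dione | CCCCCCCCCCCCCCCCCCCC1=C(O)C(=O)C=C(OC)C1=O | target

**Totals and risks**

Total step count: 3. Longest linear sequence: 3 steps (1 → 2 → 9 → 12).

Steps most likely to fail:

1. Step 3 (proposed new method). Methoxide may attack the C4–C5 dione and cleave a C–C bond faster than C6 is enolised, oxygen cyclisation onto C2 may drain material into a furanone that does not reopen, or adventitious water may hydrolyse the vinylogous ester. Fallback with known chemistry, in which the ring is bought and not closed: setting out from bromide 1, dehydrobromination (t-BuOK, THF, reflux) should give icos-1-ene F1, and ozonolysis (O3, CH2Cl2, −78 °C, then PPh3) nonadecanal F2. The three-component reductive alkylation of commercial 2,5-dihydroxy-1,4-benzoquinone with F2 and Hantzsch ester under L-proline catalysis (Knoevenagel condensation, then transfer hydrogenation) should give 2,5-dihydroxy-3-nonadecyl-1,4-benzoquinone F3. Acid-catalysed methanolysis (MeOH, H2SO4 cat., reflux) should etherify only the hydroxyl next to C6–H, not the one flanked by the alkyl chain, and brings the fallback back to the route at 12.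

2. Step 2. The first nucleophile may add twice, the first chelate may collapse early so that the acetylide attacks the freed ketone, the hindered second amide may not react, or the liberated N,O-dimethylhydroxylamine may add to the ynedione during work-up. Fallback, a stepwise protecting-group construction in place of the linchpin: setting out from 2, addition to excess diethyl oxalate (THF, −78 °C) should give ethyl 2-oxodocosanoate F4. Ketalisation (HC(OEt)3, EtOH, TsOH) should give ethyl 2,2-diethoxydocosanoate F5. BF3·OEt2-promoted addition of acetylide 6 to the ester (THF, −78 °C) should give 1,1,1,5,5-pentaethoxypentacos-2-yn-4-one F6. Aqueous acid (TFA, H2O, CH2Cl2) should cleave orthoester and ketal, and the fallback comes back to the route at 9.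

3. Step 1. Initiation with the waxy bromide may be sluggish and Wurtz homocoupling may consume it. Fallback with reversed polarity, in which 1 is the electrophile and no organometallic of the chain is needed: setting out from 1, alkylation of ethyl 1,3-dithiane-2-carboxylate (NaH, DMF/THF) should give ethyl 2-icosyl-1,3-dithiane-2-carboxylate F7, a masked α-keto ester. BF3·OEt2-promoted addition of acetylide 6 should give 4,4,4-triethoxy-1-(2-icosyl-1,3-dithian-2-yl)but-2-yn-1-one F8. Oxidative dithiane removal (PhI(OCOCF3)2, MeCN/H2O), during which the acid formed also hydrolyses the orthoester, brings the fallback back to the route at 9, so that steps 1 and 2 are both bypassed.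

**Further compounds**

F1 | step 3 | icos-1-ene | C=CCCCCCCCCCCCCCCCCCC
F2 | step 3 | nonadecanal | CCCCCCCCCCCCCCCCCCC=O
F3 | step 3 | 2,5-dihydroxy-3-nonadecyl-1,4-benzoquinone | CCCCCCCCCCCCCCCCCCCC1=C(O)C(=O)C=C(O)C1=O
F4 | step 2 | ethyl 2-oxodocosanoate | CCOC(=O)C(=O)CCCCCCCCCCCCCCCCCCCC
F5 | step 2 | ethyl 2,2-diethoxydocosanoate | CCOC(=O)C(OCC)(OCC)CCCCCCCCCCCCCCCCCCCC
F6 | step 2 | 1,1,1,5,5-pentaethoxypentacos-2-yn-4-one | CCOC(OCC)(OCC)C#CC(=O)C(OCC)(OCC)CCCCCCCCCCCCCCCCCCCC
F7 | step 1 | ethyl 2-icosyl-1,3-dithiane-2-carboxylate | CCOC(=O)C1(CCCCCCCCCCCCCCCCCCCC)SCCCS1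
F8 | step 1 | 4,4,4-triethoxy-1-(2-icosyl-1,3-dithian-2-yl)but-2-yn-1-one | CCOC(OCC)(OCC)C#CC(=O)C1(CCCCCCCCCCCCCCCCCCCC)SCCCS1
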